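## The problem

The target (26) consists of four benzene rings joined by one diaryl ether and two aryl ester bonds. Rings A and B form an asterric acid unit, and the ring B carboxyl is esterified to O-3 of a 5-methylpyrogallol (ring C). The central O-4 of ring C is esterified to the middle carboxyl (on D1) of a 5-hydroxybenzene-1,2,3-tricarboxylate (ring D), whose outer carboxyls on D2 and D6 are methyl esters.

The molecule has no stereocentre and no axis that could be configurationally stable, so the difficulties are regiochemical and chemoselective only. Ring C carries three adjacent oxygens that end in three different states (ester to ring B, ester to ring D, free hydroxyl), so its two outer oxygens must be told apart. The C–D ester is the most congested bond: its carbonyl lies between two methoxycarbonyl groups, its oxygen between two oxygenated carbons, and D1 must be distinguished from two chemically similar neighbours. The A–B ether is triply ortho-substituted and involves a chelated, salicylate-type oxygen.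

The fragile groups are the two aryl esters, which alkoxide, hydroxide or fluoride would cleave and which a neighbouring ring C phenoxide can pull across. The three methyl esters must not be exchanged, and the electron-rich phenols rule out late oxidants. The enabling feature is ring D itself: methyl esters on D2 and D6 and a hydroxyl on D4 are the substituents of dimethyl chelidonate. If the ring oxygen of that pyranone is replaced by a carbon that already carries the ring C ester, ring D and its hardest ester arise together.

## Retrosynthesis

**Global deprotection.** Target 26 is traced back to its tetra-O-benzyl ether 25, cutting four O–benzyl bonds. Hydrogenolysis is neutral, which is why benzyl is preferred over silyl or acetal groups whose removal needs fluoride or acid next to two aryl esters. The forward step only has to spare the esters.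

**B–C ester.** 25 is cut at the ester between the ring B carbonyl and O-3 of ring C, giving phenol 14 (rings C and D) and acid 23 (protected asterric acid), activated as chloride 24. Of the two depside bonds this is the less crowded and divides the molecule into halves of similar size. The C–D ester would be a poor choice for an acylation. The forward reaction needs exactly one free hydroxyl on ring C, so the outer oxygens are differentiated from the start as a benzyl ether (permanent) and a methoxymethyl ether (temporary).

**Protecting-group adjustment.** 14 comes from 13 by acid cleavage of the methoxymethyl ether, and 13 from phenol 12 by benzylation of the ring D hydroxyl. That hydroxyl is unhindered and acidic and would otherwise compete in the fragment union.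

**Ring D (key disconnection).** 12 is cut at D1–D2 and D1–D6. D1 and its carboxyl go to the phosphonoacetate 10 of the central ring C oxygen, and D2–D6 to dimethyl chelidonate 2. This removes a whole ring and reduces a hemimellitate with three differentiated carboxyls to a symmetric pyranone and a simple acetate ester. The C–D ester is then made as an unhindered phosphonoacetate ester before any crowding exists. The forward reaction must add the carbanion at C2 of the pyranone and close the carbocycle by olefination without losing the aryl ester.

**Ring C phosphonate.** 10 is cut at its ester bond into phenol 8 and diethylphosphonoacetic acid 9. The central hydroxyl of 8 is cut back to a C–H bond of the mixed benzyl/methoxymethyl diether 5, because the position between two alkoxy groups is the natural site for directed lithiation and borylation–oxidation. 5 comes from orcinol 3 through monobenzyl ether 4. The statistical monoalkylation is placed at the first step, on a commodity phenol, rather than at a late diol. Pyranone 2 is the dimethyl ester of chelidonic acid 1.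

**Asterric acid half.** Acid 23 comes from aldehyde 22 by oxidation. 22 is cut at the diaryl ether bond on the ring B side, where an ortho formyl group activates a fluoride for substitution, giving phenol 19 and fluoro aldehyde 21. The cut on the ring A side would need an electrophile deactivated by a para oxygen. 21 comes from commercial 2,6-difluoro-4-methylbenzaldehyde 20 by displacement of one fluoride with benzyl alcohol. 19 comes from methyl 3-methoxysalicylate 15 by para-formylation (16), Dakin oxidation (18, via formate 17) and selective benzylation of the unchelated hydroxyl.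

## Roads not taken

**Alternative 1:** ring B by cycloaddition. Ring B is cut into a two-carbon alkyne piece (the carbons bearing the carboxyl and the ether oxygen) and a four-carbon diene. Forward, the ring A aryloxypropiolate A2 would undergo a Diels–Alder reaction with the silyl ketene acetal diene A3. Loss of methanol and the silyl group would aromatise the adduct to the salicylate A1.
- Merits: the polarisation of both partners is matched, so the methyl, hydroxyl and ether positions are fixed by the cycloaddition. The ether oxygen is attached to an sp carbon rather than a crowded arene. The allyl ester is orthogonal to the methyl ester.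
- Weak points: an aryl ynol ether of a hindered, chelated phenol is laborious to make and its donor oxygen makes the alkyne a sluggish dienophile. The step touches only the A–B half; the C–D ester would still have to be made by acylating a hindered phenol with a hemimellitic monoacid, and ring C would still need differentiation.
- Comparison: for the diaryl ether this road is arguably better than the substitution in step 13, which relies on a poor nucleophile. The chosen plan sets against it simpler, stable intermediates for that half and a key step that removes the one bond no acylation makes well.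

**Alternative 2:** ring A by aldol aromatisation. Ring A is cut between the ether-bearing carbon and the ester-bearing carbon, leading to the open-chain enol-ether diketo ester A5 attached to ring B through an aryloxymethyl group. Forward, deprotonation of that methylene and addition to the α-keto ester carbonyl, then loss of water, would give phenol A4.
- Merits: the hindered ether becomes a simple O-alkylation of a ring B phenol. The oxygen pattern of ring A follows from the chain. The idea is polyketide-like.
- Weak points: the most acidic site of A5 is the methylene between the two ketones, so the first equivalent of base enolises and deactivates the very carbonyl that must be attacked. A 1,3,5-trioxygenated chain of this kind also closes readily through oxygen to a pyranone. As in Alternative 1, the crowded C–D ester and ring C are untouched.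
- Comparison: it avoids the aromatic substitution of the chosen route, which is a real advantage. Against this, its own key step has a built-in regiochemical handicap and it solves the easier half of the molecule.

**Alternative 3:** Baeyer–Villiger oxygen insertion. The C–D ester is cut at the ring C carbon–oxygen bond, leading back to the tetra-ortho-substituted benzophenone A7. Forward, a peracid would add to the ketone and the electron-rich dihydroxyaryl group would migrate to oxygen, giving the diol ester A6.
- Merits: the migratory preference is strongly on the right side. The central oxygen of ring C and the hindered ester form in one step. The route probably mirrors the biogenesis, and it is short if A7 is at hand.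
- Weak points: A7 has four ortho substituents around the ketone, so both its assembly and the addition of the peracid to the hydrogen-bonded carbonyl are hindered. A free resorcinol ring is itself oxidised by peracids. A6 is a symmetric diol, so the union with the asterric acid half becomes a statistical monoacylation late in the synthesis.
- Comparison: in convergence and biomimetic economy this road is at least equal. The chosen plan sets against it the absence of any oxidant near the electron-rich phenols, a ring C that is unsymmetrical from the first step, and an ester that is formed before, not after, the crowding is created.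

Key step: step 6

## Route

Assumption: the target has no stereocentre and no configurationally stable axis; it is achiral, so the requirement of a single enantiomer is met without any asymmetric step.

Step 1
Reactants: 1 chelidonic acid
Product: 2 dimethyl chelidonate (dimethyl 4-oxo-4H-pyran-2,6-dicarboxylate)
Conditions: MeOH, H2SO4 (cat.), reflux
Reagents that add atoms: methanol, CO
Why: Fischer esterification; the pyranone is stable to acid and both carboxyls are equivalent.

Step 2
Reactants: 3 orcinol (1.5 equiv)
Product: 4 3-(benzyloxy)-5-methylphenol
Conditions: BnBr (1.0 equiv), K2CO3, DMF, rt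
Reagents that add atoms: benzyl bromide, BrCc1ccccc1
Why: Williamson ether synthesis; with the diol in excess the monoether should predominate and the dibenzyl ether is removed by chromatography, a statistical step that is acceptable as the first step on a commodity phenol.

Step 3
Reactants: 4 3-(benzyloxy)-5-methylphenol
Product: 5 1-(benzyloxy)-3-(methoxymethoxy)-5-methylbenzene
Conditions: NaH, MOMCl, DMF, 0 °C → rt
Reagents that add atoms: chloromethyl methyl ether, COCCl
Why: O-alkylation of the phenoxide with an α-chloro ether (acetal protection); nothing else in the molecule is reactive.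

Step 4
Reactants: 5 1-(benzyloxy)-3-(methoxymethoxy)-5-methylbenzene
Product: 8 2-(benzyloxy)-6-(methoxymethoxy)-4-methylphenol, via aryllithium 6 (not isolated), via dimethyl arylboronate 7 (not isolated)
Conditions: n-BuLi, THF, 0 °C; B(OMe)3, −78 °C → rt; AcOH, 30% H2O2, 0 °C → rt
Reagents that add atoms: hydrogen peroxide, OO (oxygen of the new hydroxyl); n-butyllithium, [Li]CCCC (lithium of 6 only); trimethyl borate, COB(OC)OC (boron and methoxy groups of 7 only)
Why: Directed ortho-metalation at the ring position flanked by both alkoxy groups (chelation by the acetal, acidification by both oxygens), which with n-BuLi at 0 °C should be faster than benzylic deprotonation; borylation and oxidative 1,2-aryl shift from boron to oxygen then give the phenol.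

Step 5
Reactants: 8 2-(benzyloxy)-6-(methoxymethoxy)-4-methylphenol; 9 (diethoxyphosphoryl)acetic acid
Product: 10 2-(benzyloxy)-6-(methoxymethoxy)-4-methylphenyl (diethoxyphosphoryl)acetate
Conditions: DCC, DMAP (cat.), CH2Cl2, 0 °C → rt
Reagents that add atoms: none
Why: Steglich esterification; phosphonoacetic acid is activated very readily by carbodiimides, so even a phenol with two ortho substituents is acylated, and the future C–D ester is made while its carbonyl is still unhindered.

Step 6
Reactants: 2 dimethyl chelidonate; 10 2-(benzyloxy)-6-(methoxymethoxy)-4-methylphenyl (diethoxyphosphoryl)acetate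
Product: 12 dimethyl 2-{[2-(benzyloxy)-6-(methoxymethoxy)-4-methylphenoxy]carbonyl}-5-hydroxyisophthalate, via ring-opened keto phosphonate 11 (not isolated)
Conditions: 10, NaH (2.2 equiv), THF, 0 °C; then 2, 0 → 50 °C; cold 0.5 M HCl to pH 3–4
Reagents that add atoms: none
Why: The sodium carbanion of 10, a soft stabilised nucleophile, adds to C2 of 2, the β-carbon of the pyranone enone that also carries an ester, forming the D1–D2 bond; the resulting enolate expels the ring oxygen (retro-oxa-Michael) to give the open-chain dienolate 11, whose far end is a masked α-keto ester. The second equivalent of base regenerates the phosphonate carbanion, whose vinylogous enolate character lets the new C=C bond rotate into the cis arrangement needed for closure. This carbanion adds to the keto-ester carbonyl in a 6-exo-trig closure (equivalently a 6π-electrocyclisation of the trienolate), and syn-loss of diethyl phosphate in an intramolecular Horner–Wadsworth–Emmons olefination forms the D1=D6 bond. The cyclohexadienone then tautomerises irreversibly to the ring D phenoxide, which is why two equivalents of base are used. The closest known reaction types are the base-mediated conversion of 4-pyranones into 4-nitrophenols with nitromethane and the conversion of pyrylium salts into benzenes with phosphorus-stabilised carbanions; an aryl phosphonoacetate as the carbanion is an extension of these. No stereocentre is formed. The step needs attack at C2 (equivalent to C6 by symmetry) rather than at C4 or an ester carbonyl, which the deactivated vinylogous-ester character of C4 and the double activation of C2 should secure. It also needs the aryl ester to survive, which the absence of any alkoxide or hydroxide and the two ortho alkoxy groups of ring C should secure.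

Step 7
Reactants: 12 dimethyl 2-{[2-(benzyloxy)-6-(methoxymethoxy)-4-methylphenoxy]carbonyl}-5-hydroxyisophthalate
Product: 13 dimethyl 5-(benzyloxy)-2-{[2-(benzyloxy)-6-(methoxymethoxy)-4-methylphenoxy]carbonyl}isophthalate
Conditions: BnBr, K2CO3, DMF, rt
Reagents that add atoms: benzyl bromide, BrCc1ccccc1
Why: Williamson ether synthesis on an acidic, unhindered phenol; carbonate does not attack the doubly ortho-substituted aryl ester.

Step 8
Reactants: 13 dimethyl 5-(benzyloxy)-2-{[2-(benzyloxy)-6-(methoxymethoxy)-4-methylphenoxy]carbonyl}isophthalate
Product: 14 dimethyl 5-(benzyloxy)-2-{[2-(benzyloxy)-6-hydroxy-4-methylphenoxy]carbonyl}isophthalate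
Conditions: conc. HCl (cat.), MeOH–CH2Cl2, rt
Reagents that add atoms: none
Why: Acid-catalysed acetal exchange releases the phenol and dimethoxymethane; aryl benzyl ethers, methyl esters and the hindered aryl ester should be inert to dilute acid in methanol, and no phenoxide is formed that could trigger acyl migration.

Step 9
Reactants: 15 methyl 2-hydroxy-3-methoxybenzoate
Product: 16 methyl 5-formyl-2-hydroxy-3-methoxybenzoate
Conditions: hexamethylenetetramine, TFA, 85 °C; then 3 M HCl, 50 °C
Reagents that add atoms: hexamethylenetetramine, C1N2CN3CN1CN(C2)C3 (formyl carbon); water, O (formyl oxygen on hydrolysis)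
Why: Duff formylation; both positions ortho to the phenol are occupied, so the iminium electrophile attacks the para position, as in the preparation of syringaldehyde-type aldehydes.

Step 10
Reactants: 16 methyl 5-formyl-2-hydroxy-3-methoxybenzoate
Product: 18 methyl 2,5-dihydroxy-3-methoxybenzoate, via aryl formate 17 (not isolated)
Conditions: 30% H2O2, aq. NaOH (2 equiv), THF, 0 °C, N2; then 1 M HCl
Reagents that add atoms: hydrogen peroxide, OO
Why: Dakin oxidation; the para phenoxide drives aryl migration in the peroxide adduct and the formate is hydrolysed in the same flask, while short reaction time at 0 °C should spare the methyl ester.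

Step 11
Reactants: 18 methyl 2,5-dihydroxy-3-methoxybenzoate
Product: 19 methyl 5-(benzyloxy)-2-hydroxy-3-methoxybenzoate
Conditions: BnBr (1.05 equiv), K2CO3 (1.1 equiv), acetone, rt → 40 °C
Reagents that add atoms: benzyl bromide, BrCc1ccccc1
Why: Selective Williamson etherification; the 5-hydroxyl is unhindered and free, whereas the 2-hydroxyl is hydrogen-bonded to the ester and flanked on both sides, the selectivity known for gentisate esters.

Step 12
Reactants: 20 2,6-difluoro-4-methylbenzaldehyde
Product: 21 2-(benzyloxy)-6-fluoro-4-methylbenzaldehyde
Conditions: BnOH (1.0 equiv), NaH (1.05 equiv), THF, 0 °C → rt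
Reagents that add atoms: benzyl alcohol, OCc1ccccc1
Why: Nucleophilic aromatic substitution of a fluoride ortho to the formyl group; the alkoxy group introduced first lowers the reactivity of the second fluoride, so monosubstitution is expected.

Step 13
Reactants: 19 methyl 5-(benzyloxy)-2-hydroxy-3-methoxybenzoate; 21 2-(benzyloxy)-6-fluoro-4-methylbenzaldehyde
Product: 22 methyl 5-(benzyloxy)-2-[3-(benzyloxy)-2-formyl-5-methylphenoxy]-3-methoxybenzoate
Conditions: Cs2CO3, DMSO, 100 °C
Reagents that add atoms: none
Why: Nucleophilic aromatic substitution (addition–elimination) of the remaining ortho-formyl-activated fluoride by the caesium phenoxide; the para benzyloxy group raises the nucleophilicity of the otherwise chelated phenoxide, and there is only one position where substitution can occur.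

Step 14
Reactants: 22 methyl 5-(benzyloxy)-2-[3-(benzyloxy)-2-formyl-5-methylphenoxy]-3-methoxybenzoate
Product: 23 2-(benzyloxy)-6-[4-(benzyloxy)-2-methoxy-6-(methoxycarbonyl)phenoxy]-4-methylbenzoic acid
Conditions: NaClO2, NaH2PO4, 2-methyl-2-butene, t-BuOH–THF–H2O, rt
Reagents that add atoms: sodium chlorite, [Na+].[O-]Cl=O
Why: Pinnick oxidation of the aldehyde; the alkene scavenges hypochlorous acid so the electron-rich rings are not chlorinated, and esters and benzyl ethers are untouched.

Step 15
Reactants: 23 2-(benzyloxy)-6-[4-(benzyloxy)-2-methoxy-6-(methoxycarbonyl)phenoxy]-4-methylbenzoic acid; 14 dimethyl 5-(benzyloxy)-2-{[2-(benzyloxy)-6-hydroxy-4-methylphenoxy]carbonyl}isophthalate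
Product: 25 dimethyl 5-(benzyloxy)-2-{[2-(benzyloxy)-6-({2-(benzyloxy)-6-[4-(benzyloxy)-2-methoxy-6-(methoxycarbonyl)phenoxy]-4-methylbenzoyl}oxy)-4-methylphenoxy]carbonyl}isophthalate, via acid chloride 24 (not isolated)
Conditions: 23, (COCl)2, DMF (cat.), CH2Cl2, 0 °C → rt, evaporate; then 14, DMAP (0.2 equiv), Et3N added last, CH2Cl2, −20 °C → rt
Reagents that add atoms: oxalyl chloride, O=C(Cl)C(=O)Cl (chlorine of 24 only; no atoms remain in 25)
Why: Acid chloride formation and DMAP-catalysed acylation of a phenol, the standard depside coupling; 2,6-dioxygenated benzoyl chlorides are stable and reactive, 14 has a single free hydroxyl, and adding the base last at low temperature keeps the phenoxide concentration low.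

Step 16
Reactants: 25 tetra-O-benzyl derivative of the target (full name in step 15)
Product: 26 target
Conditions: H2 (1 atm), 10% Pd/C, EtOAc, rt
Reagents that add atoms: none
Why: Catalytic hydrogenolysis of four aryl benzyl ethers under neutral, alcohol-free conditions, the classical last step of depside syntheses; aryl esters, methyl esters and the diaryl ether are not reduced.

## Compound list

1 | chelidonic acid (4-oxo-4H-pyran-2,6-dicarboxylic acid) | O=C(O)c1cc(=O)cc(C(=O)O)o1 | starting material
2 | dimethyl chelidonate | COC(=O)c1cc(=O)cc(C(=O)OC)o1 | intermediate
3 | orcinol (5-methylbenzene-1,3-diol) | Cc1cc(O)cc(O)c1 | starting material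
4 | 3-(benzyloxy)-5-methylphenol | Cc1cc(O)cc(OCc2ccccc2)c1 | intermediate
5 | 1-(benzyloxy)-3-(methoxymethoxy)-5-methylbenzene | COCOc1cc(C)cc(OCc2ccccc2)c1 | intermediate
6 | [2-(benzyloxy)-6-(methoxymethoxy)-4-methylphenyl]lithium | [Li]c1c(OCc2ccccc2)cc(C)cc1OCOC | intermediate (not isolated)
7 | dimethyl [2-(benzyloxy)-6-(methoxymethoxy)-4-methylphenyl]boronate | COB(OC)c1c(OCc2ccccc2)cc(C)cc1OCOC | intermediate (not isolated)
8 | 2-(benzyloxy)-6-(methoxymethoxy)-4-methylphenol | COCOc1cc(C)cc(OCc2ccccc2)c1O | intermediate
9 | (diethoxyphosphoryl)acetic acid | CCOP(=O)(OCC)CC(=O)O | starting material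
10 | 2-(benzyloxy)-6-(methoxymethoxy)-4-methylphenyl (diethoxyphosphoryl)acetate | CCOP(=O)(OCC)CC(=O)Oc1c(OCc2ccccc2)cc(C)cc1OCOC | intermediate
11 | 1-[2-(benzyloxy)-6-(methoxymethoxy)-4-methylphenyl] 8-methyl 2-(diethoxyphosphoryl)-3-(methoxycarbonyl)-5,7-dioxooct-3-enedioate (drawn as the neutral keto form; present as its sodium dienolate, racemic at C2 and labile in alkene geometry, so no descriptors) | COC(=O)C(=O)CC(=O)C=C(C(=O)OC)C(C(=O)Oc1c(OCc2ccccc2)cc(C)cc1OCOC)P(=O)(OCC)OCC | intermediate (not isolated)
12 | dimethyl 2-{[2-(benzyloxy)-6-(methoxymethoxy)-4-methylphenoxy]carbonyl}-5-hydroxyisophthalate | COCOc1cc(C)cc(OCc2ccccc2)c1OC(=O)c1c(C(=O)OC)cc(O)cc1C(=O)OC | intermediate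
13 | dimethyl 5-(benzyloxy)-2-{[2-(benzyloxy)-6-(methoxymethoxy)-4-methylphenoxy]carbonyl}isophthalate | COCOc1cc(C)cc(OCc2ccccc2)c1OC(=O)c1c(C(=O)OC)cc(OCc2ccccc2)cc1C(=O)OC | intermediate
14 | dimethyl 5-(benzyloxy)-2-{[2-(benzyloxy)-6-hydroxy-4-methylphenoxy]carbonyl}isophthalate | Cc1cc(O)c(OC(=O)c2c(C(=O)OC)cc(OCc3ccccc3)cc2C(=O)OC)c(OCc2ccccc2)c1 | intermediate
15 | methyl 2-hydroxy-3-methoxybenzoate | COC(=O)c1cccc(OC)c1O | starting material
16 | methyl 5-formyl-2-hydroxy-3-methoxybenzoate | COC(=O)c1cc(C=O)cc(OC)c1O | intermediate
17 | methyl 5-(formyloxy)-2-hydroxy-3-methoxybenzoate | COC(=O)c1cc(OC=O)cc(OC)c1O | intermediate (not isolated)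
18 | methyl 2,5-dihydroxy-3-methoxybenzoate | COC(=O)c1cc(O)cc(OC)c1O | intermediate
19 | methyl 5-(benzyloxy)-2-hydroxy-3-methoxybenzoate | COC(=O)c1cc(OCc2ccccc2)cc(OC)c1O | intermediate
20 | 2,6-difluoro-4-methylbenzaldehyde | Cc1cc(F)c(C=O)c(F)c1 | starting material
21 | 2-(benzyloxy)-6-fluoro-4-methylbenzaldehyde | Cc1cc(F)c(C=O)c(OCc2ccccc2)c1 | intermediate
22 | methyl 5-(benzyloxy)-2-[3-(benzyloxy)-2-formyl-5-methylphenoxy]-3-methoxybenzoate | COC(=O)c1cc(OCc2ccccc2)cc(OC)c1Oc1cc(C)cc(OCc2ccccc2)c1C=O | intermediate
23 | 2-(benzyloxy)-6-[4-(benzyloxy)-2-methoxy-6-(methoxycarbonyl)phenoxy]-4-methylbenzoic acid | COC(=O)c1cc(OCc2ccccc2)cc(OC)c1Oc1cc(C)cc(OCc2ccccc2)c1C(=O)O | intermediate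
24 | 2-(benzyloxy)-6-[4-(benzyloxy)-2-methoxy-6-(methoxycarbonyl)phenoxy]-4-methylbenzoyl chloride | COC(=O)c1cc(OCc2ccccc2)cc(OC)c1Oc1cc(C)cc(OCc2ccccc2)c1C(=O)Cl | intermediate (not isolated)
25 | tetra-O-benzyl derivative of the target (name in step 15) | COC(=O)c1cc(OCc2ccccc2)cc(OC)c1Oc1cc(C)cc(OCc2ccccc2)c1C(=O)Oc1cc(C)cc(OCc2ccccc2)c1OC(=O)c1c(C(=O)OC)cc(OCc2ccccc2)cc1C(=O)OC | intermediate
26 | dimethyl 5-hydroxy-2-{[2-hydroxy-6-({2-hydroxy-6-[4-hydroxy-2-methoxy-6-(methoxycarbonyl)phenoxy]-4-methylbenzoyl}oxy)-4-methylphenoxy]carbonyl}isophthalate (achiral) | COC(=O)c1cc(O)cc(OC)c1Oc1cc(C)cc(O)c1C(=O)Oc1cc(C)cc(O)c1OC(=O)c1c(C(=O)OC)cc(O)cc1C(=O)OC | target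

## Step count and risks

Total: 16 steps. Longest linear sequence: 9 steps (steps 2, 3, 4, 5, 6, 7, 8, 15, 16, from orcinol).

**Step 6 (key step).** The pyranone-to-phenol ring transformation is known with nitromethane, and the phosphorus-mediated closure is known from pyrylium salts. The pairing of a pyranone with an aryl phosphonoacetate has to be shown. Most likely to go wrong:
- loss of the aryloxide from the carbanion of 10 (elimination to a phosphoryl ketene);
- addition of the carbanion to an ester carbonyl instead of C2;
- arrest at the open-chain diketonate, because enolisation of the α-keto ester slows the ring closure.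

Fallback: keep the same ring construction but use a robust ester that tolerates stronger base and heat, setting out from 2 and returning at 13. Pyranone 2 would be treated with commercial tert-butyl diethylphosphonoacetate (t-BuOK, t-BuOH–THF, heat) to give 2-tert-butyl 1,3-dimethyl 5-hydroxybenzene-1,2,3-tricarboxylate F1. Benzylation (BnBr, K2CO3) would give the benzyl ether F2. Trifluoroacetic acid would cleave only the tert-butyl ester to give 4-(benzyloxy)-2,6-bis(methoxycarbonyl)benzoic acid F3. Oxalyl chloride would give the acid chloride F4, which would acylate phenol 8 (Et3N, DMAP) to give 13. The price is that the congested ester is then made by acylation.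

**Step 13.** The substitution may be sluggish: the phenoxide of 19 is hindered and chelated, and the fluoride of 21 is activated by a single formyl group whose pull is weakened by the ortho benzyloxy donor. At the temperature needed the aldehyde may disproportionate.

Fallback, from 19 and 20, returning at 22: 19 would first be coupled with the more electrophilic difluoride 20 (K2CO3, DMF, 70 °C) to give methyl 5-(benzyloxy)-2-(3-fluoro-2-formyl-5-methylphenoxy)-3-methoxybenzoate F5. The remaining fluoride would then be replaced by hydroxyl with benzaldoxime and Cs2CO3 in DMSO (an oximate as hydroxide surrogate, which does not transesterify the methyl ester), giving methyl 5-(benzyloxy)-2-(2-formyl-3-hydroxy-5-methylphenoxy)-3-methoxybenzoate F6. Benzylation of F6 (BnBr, K2CO3) gives 22.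

**Step 15.** Both partners are hindered, so acylation may be slow. Under base the phenoxide of 14 may attack the neighbouring ring D ester and shift that acyl group to the outer oxygen before the intended acylation occurs.

Fallback, from 23 and 14, returning at 25: replace the base-mediated acid chloride coupling by the acid-mediated mixed-anhydride condensation. Acid 23 and trifluoroacetic anhydride in toluene would give the mixed 2-(benzyloxy)-6-[4-(benzyloxy)-2-methoxy-6-(methoxycarbonyl)phenoxy]-4-methylbenzoic trifluoroacetic anhydride F7. This acylates 14 through an acylium-like species without any base, so no phenoxide and hence no migration pathway exists.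

**Step 10.** Alkaline peroxide may saponify the methyl ester or oxidise the product hydroquinone further to the quinone.

Fallback, from 15, returning at 18 (it also replaces step 9): Teuber oxidation of 15 with Fremy's salt in buffered aqueous acetone would give methyl 5-methoxy-3,6-dioxocyclohexa-1,4-diene-1-carboxylate F8. Reduction with sodium dithionite gives 18 under non-basic conditions.

## Further compounds

F1 | step 6 | 2-tert-butyl 1,3-dimethyl 5-hydroxybenzene-1,2,3-tricarboxylate | COC(=O)c1cc(O)cc(C(=O)OC)c1C(=O)OC(C)(C)C
F2 | step 6 | 2-tert-butyl 1,3-dimethyl 5-(benzyloxy)benzene-1,2,3-tricarboxylate | COC(=O)c1cc(OCc2ccccc2)cc(C(=O)OC)c1C(=O)OC(C)(C)C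
F3 | step 6 | 4-(benzyloxy)-2,6-bis(methoxycarbonyl)benzoic acid | COC(=O)c1cc(OCc2ccccc2)cc(C(=O)OC)c1C(=O)O
F4 | step 6 | 4-(benzyloxy)-2,6-bis(methoxycarbonyl)benzoyl chloride | COC(=O)c1cc(OCc2ccccc2)cc(C(=O)OC)c1C(=O)Cl
F5 | step 13 | methyl 5-(benzyloxy)-2-(3-fluoro-2-formyl-5-methylphenoxy)-3-methoxybenzoate | COC(=O)c1cc(OCc2ccccc2)cc(OC)c1Oc1cc(C)cc(F)c1C=O
F6 | step 13 | methyl 5-(benzyloxy)-2-(2-formyl-3-hydroxy-5-methylphenoxy)-3-methoxybenzoate | COC(=O)c1cc(OCc2ccccc2)cc(OC)c1Oc1cc(C)cc(O)c1C=O
F7 | step 15 | 2-(benzyloxy)-6-[4-(benzyloxy)-2-methoxy-6-(methoxycarbonyl)phenoxy]-4-methylbenzoic trifluoroacetic anhydride | COC(=O)c1cc(OCc2ccccc2)cc(OC)c1Oc1cc(C)cc(OCc2ccccc2)c1C(=O)OC(=O)C(F)(F)F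
F8 | step 10 | methyl 5-methoxy-3,6-dioxocyclohexa-1,4-diene-1-carboxylate | COC(=O)C1=CC(=O)C=C(OC)C1=O
A1 | alternative 1 | allyl 2-[4-(benzyloxy)-2-methoxy-6-(methoxycarbonyl)phenoxy]-6-hydroxy-4-methylbenzoate | COC(=O)c1cc(OCc2ccccc2)cc(OC)c1Oc1cc(C)cc(O)c1C(=O)OCC=C
A2 | alternative 1 | allyl 3-[4-(benzyloxy)-2-methoxy-6-(methoxycarbonyl)phenoxy]prop-2-ynoate | COC(=O)c1cc(OCc2ccccc2)cc(OC)c1OC#CC(=O)OCC=C
A3 | alternative 1 | [(1-methoxy-3-methylbuta-1,3-dien-1-yl)oxy]trimethylsilane | COC(O[Si](C)(C)C)=CC(C)=C
A4 | alternative 2 | tert-butyl 2-(benzyloxy)-6-[4-hydroxy-2-methoxy-6-(methoxycarbonyl)phenoxy]-4-methylbenzoate | COC(=O)c1cc(O)cc(OC)c1Oc1cc(C)cc(OCc2ccccc2)c1C(=O)OC(C)(C)C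
A5 | alternative 2 | tert-butyl 2-(benzyloxy)-6-[(2,7-dimethoxy-4,6,7-trioxohept-2-en-1-yl)oxy]-4-methylbenzoate | COC(=O)C(=O)CC(=O)C=C(OC)COc1cc(C)cc(OCc2ccccc2)c1C(=O)OC(C)(C)C
A6 | alternative 3 | dimethyl 5-(benzyloxy)-2-[(2,6-dihydroxy-4-methylphenoxy)carbonyl]isophthalate | Cc1cc(O)c(OC(=O)c2c(C(=O)OC)cc(OCc3ccccc3)cc2C(=O)OC)c(O)c1
A7 | alternative 3 | dimethyl 5-(benzyloxy)-2-(2,6-dihydroxy-4-methylbenzoyl)isophthalate | Cc1cc(O)c(C(=O)c2c(C(=O)OC)cc(OCc3ccccc3)cc2C(=O)OC)c(O)c1
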